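## Analysis of the target

Atom labels used below: quinoline numbers for the pyridine and its cyclohexane ring (N1, C2, C3, C4, C4a, C5–C8, C8a); C9 is the CH2 on C4, C10 the bridgehead CH, C11 the CH that carries hexyl, Oa the pyran oxygen between C10 and C5, Ob the dioxolane oxygen between C11 and C5; C12 is the ketone carbon on C3, C13 the carbinol carbon, C14 the CH2 on C2, C15/C16 the vinyl carbons.

A pentasubstituted pyridine is the hub of four further rings: a cyclopentanone (C3–C12–C13–C14–C2), a cyclohexane (C4a–C5–C6–C7–C8–C8a), a pyran (C4–C9–C10–Oa–C5–C4a) and a dioxolane (C5–Oa–C10–C11–Ob). Pyran and dioxolane together form a 6,8-dioxabicyclo[3.2.1]octane whose ketal carbon C5 is also a ring atom of the cyclohexane.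

There are five stereocentres, all S in this labelling. C5, C10 and C11 are locked together in the bicycle (bridgeheads cis by necessity, hexyl exo, on the side of the one-atom bridge Oa). The C6 hydroxyl is cis to Ob on the cyclohexane. C13, a tertiary carbinol with vinyl on the far side of the pyridine, has no stereochemical contact with the other four.

The sensitive groups are the tertiary α-hydroxy ketone with its vinyl group (base), the ketal (acid), and the picolyl-type methylenes C8, C9 and C14; a carbanion at C9 could expel Oa.

The difficulties are the fully substituted C5 (two oxygens, an arene carbon and an oxygenated carbon as neighbours), five different carbon substituents on one pyridine, and a remote quaternary stereocentre that only a reagent or catalyst can set.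

One further constraint shapes the route: with a carbonyl at C5, any C6–C7 or C7–C8 unsaturation would make the carbocycle the keto tautomer of a 5-hydroxyquinoline. Oxygen at C6 therefore has to be carried on a saturated ring.

The strategy rests on C5, Oa and C10, three contiguous atoms held side by side on C4a and C4. They are the three atoms of a cyclic carbonyl ylide made from a C5 ketone and a C4 diazoacetyl group, and C11, Ob and the hexyl chain are the carbonyl group of heptanal.

## Retrosynthetic reasoning

**Vinyl group (30 ⇐ 29 ⇐ 28 ⇐ 27 ⇐ 26).** The two O–Si bonds are cut first, then the C15=C16 double bond, which leads back to keto aldehyde 28 and a one-carbon ylide. The aldehyde carbon C15 is the ester carbon of 26; because an ester cannot be brought to the aldehyde level beside a ketone, both carbonyls are taken down to diol 27 and brought back up together. The cut is placed here because the ester is the group that makes the two preceding disconnections possible.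

**C13–O bond (26 ⇐ 25 ⇐ 24).** The tertiary hydroxyl is removed from the doubly activated position of β-keto ester 24. The forward reaction is an electrophilic hydroxylation; since C13 is remote from all other stereocentres it has to be catalyst-controlled, and any error shows up as a separable diastereomer.

**C6–H bond and the two masked carbonyls (24 ⇐ 22 ⇐ 21).** The C6 carbinol is traced to a ketone, reduced from the face opposite Ob. That ketone and the C12 ketone are both released from 21 by one acid hydrolysis (a dioxolane and an enamine). In the reduction the β-keto ester is shielded as its enolate, so that only C6 is reduced.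

**C9–O bond (21 ⇐ 20 ⇐ 19 ⇐ 18).** The C9 methylene is traced to the ketone that the key step leaves behind. Removal goes through the alcohol and a radical, because a radical at C9 does not expel Oa whereas an anion would.

**C12–C13 bond (18 ⇐ 17).** The cyclopentene ring is opened to a nitrile on C3 and a propanoate arm on C2. The nitrile is chosen as the latent C12 ketone because, unlike a ketone or ester at C3, it cannot reach the carbenoid in the key step. The closure is placed directly after the key step, while C9 is still a ketone: no acidic C9–H is then present under base, and no alkoxide is ever formed beside the nitrile.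

**Key disconnection (17 ⇐ 14 + 15).** C10–C11 and Ob–C5 are cut (cycloaddition), then Oa–C10 (ylide formation). This removes two rings, three skeletal bonds and three stereocentres at once and leaves an achiral, fully substituted pyridine 14 and heptanal 15. The C6 oxygen is carried in 14 as a spiro-dioxolane: it is achiral, so the faces of the ylide stay enantiotopic, and it keeps the carbocycle saturated, so that the C5 ketone has no α-hydrogen and cannot aromatise.

**Diazoacetyl group (14 ⇐ 12 ⇐ 11).** The C9–C10 bond is cut to acid 12 and a one-carbon diazo nucleophile. The carboxyl group is traced to a 2-furyl group in 11, which avoids having to tell two esters apart.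

**Pyridine (11 ⇐ 10 ⇐ 4 + 8 + 9).** After dehydrogenation, the dihydropyridine 10 is cut at C4–C4a, C3–C4 and N1–C2 into enaminone 4, ketonitrile 8 and furfural 9. All five pyridine substituents are in place after this one condensation.

**Building blocks (4 ⇐ 3 ⇐ 2 ⇐ 1; 8 ⇐ 5 + 6).** The enaminone comes from dione 3, made from enone ketal 1 by epoxidation and epoxide-to-diketone isomerisation, which puts a carbonyl next to the ketal carbon. The ketonitrile comes from acylation of cyanoacetic acid 5 with acid chloride 6.

## Alternatives that were turned down

**Alternative 1:** The C9–C10 and Oa–C5 bonds are cut so that the pyran appears as a δ-lactone whose carbonyl carbon is the future C5. In the forward sense the 4-methyl group of pyridine ester A3 is deprotonated with LiN(iPr)2, transmetalated with MgBr2 and added to the enantiopure α-alkoxy aldehyde A2; the alkoxide closes onto the ester and gives lactone A1.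
- For it: C11 is bought as a stereocentre and C10 follows by chelation control. This is old, dependable chemistry, and on the security of absolute configuration it is stronger than the chosen route, which relies on a chiral dirhodium carboxylate and an aliphatic aldehyde.
- Against it: A1 contains neither the cyclohexane nor the ketal. The lactone carbonyl must be turned into a ketone bearing the C6–C8 chain, that chain must be joined to the still unsubstituted pyridine carbon next to nitrogen by a C–H functionalisation, C6 must be oxygenated with control, and only then can the ketal close. The cyclopentanone has to be carried protected throughout and still needs hydroxyl and vinyl.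
- Comparison: the chosen route gives up the chiral-pool certainty but forms C10–C11, C5–Ob and C10–Oa in one step on a pyridine that already carries all five substituents, and is much shorter after the key step.

**Alternative 2:** The C12–C13 bond is cut last. In the forward sense the carbene from triazolium salt A6 (the enantiomer that gives the required C13 configuration) and Et3N converts the C3 aldehyde of A5 into its acyl-anion equivalent, which adds to the tethered α,α-dimethoxy ketone and gives A4, closing the cyclopentanone and setting C13.
- For it: the tertiary α-hydroxy ketone is made directly, at the right oxidation level, by an established catalytic asymmetric aldehyde–ketone benzoin. This is clearly more direct than the chosen endgame (hydroxylation, then five redox and protecting-group steps), and on that point it is the stronger plan.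
- Against it: it is an endgame only. A5 already contains the bridged ketal, the C6 carbinol and a pentasubstituted pyridine with an aldehyde and an oxopropyl chain, and the benzoin does nothing to build them. The ketone partner has acidic picolyl α-hydrogens, so an aldol onto the aldehyde competes. Turning the acetal of A4 into vinyl passes through the same fragile α-oxygenated β-keto aldehyde as 28.
- Comparison: the chosen strategy spends its key step on the part of the molecule that is hardest to build; the benzoin could in principle be grafted onto it later.

**Alternative 3:** Three pyridine bonds are cut (C2–C3, C4–C4a, N1–C8a). In the forward sense CpCo(CO)2 cyclotrimerises cyano-diyne A8, in which nitrile, ynone and terminal alkyne hang from a tetrasubstituted dioxolane, and gives A7; pyridine, cyclopentanone and pyran form together.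
- For it: three rings per step against two, regiochemistry fixed by the tethers, and C6, C10 and C11 set beforehand on a small fragment. In convergence it is the stronger plan.
- Against it: the ketal carbon C5 must already be a defined stereocentre in the unconstrained dioxolane A8, and ketalisation of an alkynyl ketone offers no bias between the two epimers. In the chosen route C5 is set together with C10 by one suprafacial addition. The cyclisation has to pull the alkyne termini across the dioxolane into a bridged bicycle, and the ynone and propargylic ketal are exposed to the metal. A7 still has a free pyridine C–H, so the cyclohexane must be closed afterwards with the chloroalkyl arm, and hydroxyl and vinyl remain to be added.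
- Comparison: more risk before the key step and more work after it.

Key step: step 9

Assumptions: compound 1 is taken as a catalogue compound. The S-configured dirhodium carboxylate in step 9 and cinchonidine in step 16 are assumed to deliver the faces drawn; the latter by analogy with cinchona-alkaloid hydroxylations of carbocyclic 1-indanone-2-carboxylates.

## Route

Step 1
Reactants: 1 1,4-dioxaspiro[4.5]dec-6-en-8-one
Product: 2 rac-6,7-epoxy-1,4-dioxaspiro[4.5]decan-8-one
Conditions: 30% H2O2, NaOH (cat.), MeOH, 0 °C
Reagents that add atoms: hydrogen peroxide, OO
Why: Nucleophilic (Weitz–Scheffer) epoxidation of the enone; hydroperoxide adds to the β-carbon and the enolate closes the oxirane, the ketal being inert to base.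

Step 2
Reactants: 2 rac-6,7-epoxy-1,4-dioxaspiro[4.5]decan-8-one
Product: 3 1,4-dioxaspiro[4.5]decane-6,8-dione
Conditions: Pd(PPh3)4 (3 mol %), Ph2PCH2CH2PPh2 (3 mol %), toluene, 100 °C
Reagents that add atoms: none
Why: Zerovalent-palladium-catalysed isomerisation of an α,β-epoxy ketone to a β-diketone (oxidative addition at the Cα–O bond, β-hydride elimination, tautomerisation); it places the second carbonyl on the carbon next to the ketal.

Step 3
Reactants: 3 1,4-dioxaspiro[4.5]decane-6,8-dione
Product: 4 8-amino-1,4-dioxaspiro[4.5]dec-7-en-6-one
Conditions: NH4OAc, toluene, reflux (Dean–Stark)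
Reagents that add atoms: ammonium acetate, CC(=O)[O-].[NH4+]
Why: Enaminone formation from a cyclic 1,3-dione; ammonia should condense at the carbonyl remote from the quaternary ketal carbon, as heteroatom nucleophiles do with 4,4-disubstituted cyclohexane-1,3-diones, which leaves the hindered carbonyl as the future C5 ketone.

Step 4
Reactants: 5 cyanoacetic acid; 6 methyl 4-chloro-4-oxobutanoate
Product: 8 methyl 5-cyano-4-oxopentanoate, via acylcyanoacetic acid 7 (not isolated)
Conditions: 5 (2 equiv), n-BuLi (4 equiv), THF, −78 → 0 °C; 6 (1 equiv), −78 °C; 1 M HCl, rt
Reagents that add atoms: none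
Why: C-acylation of the cyanoacetate dianion by the acid chloride (the methyl ester is untouched at −78 °C), then decarboxylation of the β-keto acid on acidification; the second equivalent of dianion takes up the acidic proton of the acylated product.

Step 5
Reactants: 4 8-amino-1,4-dioxaspiro[4.5]dec-7-en-6-one; 8 methyl 5-cyano-4-oxopentanoate; 9 furan-2-carbaldehyde
Product: 10 methyl 3-[3′-cyano-4′-(furan-2-yl)-5′-oxo-1′,4′,7′,8′-tetrahydro-5′H-spiro[1,3-dioxolane-2,6′-quinolin]-2′-yl]propanoate (racemic at C4′)
Conditions: piperidine (cat.), EtOH, reflux
Reagents that add atoms: none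
Why: Hantzsch-type three-component condensation: Knoevenagel condensation of 9 with the active methylene of 8, Michael addition of the enaminone carbon of 4, and cyclodehydration of the amine onto the ketone; the C4′ stereocentre is removed in the next step.

Step 6
Reactants: 10 the dihydropyridine of step 5
Product: 11 methyl 3-[3′-cyano-4′-(furan-2-yl)-5′-oxo-7′,8′-dihydro-5′H-spiro[1,3-dioxolane-2,6′-quinolin]-2′-yl]propanoate
Conditions: DDQ (1.1 equiv), CH2Cl2, rt
Reagents that add atoms: none
Why: Dehydrogenation of a 1,4-dihydropyridine to the pyridine; a 4-heteroaryl group is retained because it is not a stabilised leaving radical.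

Step 7
Reactants: 11 the 4-furylpyridine of step 6
Product: 12 3′-cyano-2′-(3-methoxy-3-oxopropyl)-5′-oxo-7′,8′-dihydro-5′H-spiro[1,3-dioxolane-2,6′-quinoline]-4′-carboxylic acid
Conditions: RuCl3·xH2O (5 mol %), NaIO4 (excess), CCl4/MeCN/H2O, rt
Reagents that add atoms: sodium periodate, [Na+].[O-]I(=O)(=O)=O; water, O
Why: Oxidative degradation of a furan to a carboxylic acid by catalytic RuO4; the electron-poor pyridine, nitrile, ester and ketal are not attacked, and no ester differentiation is needed.

Step 8
Reactants: 12 the pyridine-4-carboxylic acid of step 7
Product: 14 methyl 3-[3′-cyano-4′-(2-diazoacetyl)-5′-oxo-7′,8′-dihydro-5′H-spiro[1,3-dioxolane-2,6′-quinolin]-2′-yl]propanoate, via mixed isobutyl carbonic anhydride 13 (not isolated)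
Conditions: i-BuOCOCl, N-methylmorpholine, THF, −15 °C; CH2N2 (excess), Et2O, 0 °C → rt
Reagents that add atoms: diazomethane, C=[N+]=[N-]; isobutyl chloroformate, CC(C)COC(=O)Cl (its atoms stay only in 13)
Why: Acylation of diazomethane by a mixed anhydride; the carboxylate is activated under base so that the open keto acid reacts, not a cyclic pseudo-acid chloride, which is the usual hazard of keto acids under acid-chloride conditions.

Step 9
Reactants: 14 the diazoketone of step 8; 15 heptanal
Product: 17 cycloadduct (5S,10R,11S): 6,8-dioxabicyclo[3.2.1]octane fused to the pyridine; C9 ketone; C6 spiro-dioxolane; C3 nitrile; C2 methyl propanoate arm; hexyl exo on C11, via carbonyl ylide 16 (not isolated)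
Conditions: Rh2(S-PTTL)4 (dirhodium tetrakis[(S)-N-phthaloyl-tert-leucinate], 2 mol %), 15 (5 equiv), PhCF3, 4 Å sieves, 0 °C, slow addition of 14
Reagents that add atoms: none
Why: The divalent-rhodium carboxylate removes nitrogen from 14, and the electrophilic carbenoid carbon C10 is captured by a lone pair of the C5 ketone oxygen, which the pyridine holds syn and coplanar; the pyran ring closes by attack of oxygen on the Rh=C carbon (six-membered, exo to the Rh=C bond) and gives the pyrylium-olate-type ylide 16. Heptanal then adds across C10 and C5 in a concerted suprafacial [3+2] cycloaddition, its carbonyl carbon bonding to the enolate-like terminus C10 and its oxygen to the oxocarbenium terminus C5, which closes the dioxolane and with it the bicycle. The closest known reaction type is the dirhodium-catalysed tandem ylide formation–cycloaddition of ortho-acylaryl diazomethyl ketones with aldehydes, including its enantioselective form with N-phthaloyl amino acid carboxylates. C5 and C10 are bridgeheads and are set together; which face of the planar ylide is attacked, and hence their absolute configuration, is decided by the chiral carboxylate ligands, which stay associated with the ylide. C11 follows from the exo orientation of the aldehyde, hexyl turned toward Oa and away from the pyridine and its carbocycle. Chemoselectivity comes from the substrate: the nitrile is linear and cannot reach the carbenoid, the ester is nine atoms away, a dioxolane oxygen would need a seven-membered ring, the pyridine nitrogen is flanked by two alkyl groups, and the C5 ketone has no α-hydrogen. Regiochemistry follows the polarity of the ylide, and slow addition into excess aldehyde keeps the ylide from dimerising.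

Step 10
Reactants: 17 the cycloadduct of step 9
Product: 18 enamino ester: new cyclopentene ring C12(NH2)=C13(CO2Me)–C14H2 fused at C2–C3; C9 ketone, bicyclic ketal and dioxolane unchanged
Conditions: t-BuOK (1.1 equiv), THF, 0 °C → rt; aq. NH4Cl
Reagents that add atoms: none
Why: Thorpe–Ziegler-type closure: the ester enolate adds to the ortho nitrile (5-exo-dig) and the imine tautomerises to the vinylogous carbamate; picolyl deprotonations are reversible and unproductive. At this stage C9 is a ketone with a non-enolisable bridgehead neighbour, so base cannot open the ketal.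

Step 11
Reactants: 18 the enamino ester of step 10
Product: 19 C9 alcohol of 18 (C9 configuration immaterial)
Conditions: NaBH4, THF/MeOH, 0 °C
Reagents that add atoms: none
Why: Borohydride reduction of the aryl ketone; the vinylogous carbamate and both ketals are inert, and with the nitrile already consumed the alkoxide has nothing to cyclise onto.

Step 12
Reactants: 19 the C9 alcohol of step 11
Product: 20 O-phenyl thionocarbonate of 19
Conditions: PhOC(S)Cl, pyridine, 4-(dimethylamino)pyridine (cat.), CH2Cl2, 0 °C → rt
Reagents that add atoms: O-phenyl chlorothionoformate, S=C(Cl)Oc1ccccc1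
Why: Thioacylation of the secondary alcohol; the enamine nitrogen is a hydrogen-bonded vinylogous carbamate nitrogen and should not compete.

Step 13
Reactants: 20 the thionocarbonate of step 12
Product: 21 C9-deoxygenated enamino ester (C9 is CH2)
Conditions: Bu3SnH, azobisisobutyronitrile (cat.), toluene, 90 °C
Reagents that add atoms: none
Why: Barton–McCombie deoxygenation through a benzylic-type C9 radical; a radical, unlike an anion, does not expel the β-oxygen Oa, and thermal syn elimination would need a bridgehead alkene.

Step 14
Reactants: 21 the deoxygenated enamino ester of step 13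
Product: 22 diketo ester: C6 ketone and C12 ketone with CO2Me on C13 (keto–enol and C13-epimer mixture)
Conditions: 2 M HCl, THF, 45 °C
Reagents that add atoms: water, O
Why: Acid hydrolysis of the enamine (C-protonation, iminium hydrolysis) and of the dioxolane in one operation; the bicyclic ketal is deactivated by the electron-poor pyridine and re-closes intramolecularly if it opens.

Step 15
Reactants: 22 the diketo ester of step 14
Product: 24 (6S)-C6 alcohol with intact β-keto ester, via sodium enolate 23 (not isolated)
Conditions: NaOMe (1.1 equiv), MeOH, 0 °C; NaBH4, −20 °C; aq. NH4Cl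
Reagents that add atoms: sodium methoxide, C[O-].[Na+] (its sodium stays only in 23)
Why: The β-keto ester is held as its enolate, which borohydride does not reduce, so only the C6 ketone reacts. Oa lies near the carbonyl plane and Ob perpendicular to it, so Felkin–Anh (axial) attack anti to the C5–Ob bond should place the hydroxyl cis to Ob (6S).

Step 16
Reactants: 24 the C6 alcohol of step 15
Product: 25 (13R)-α-hydroxy β-keto ester
Conditions: cinchonidine (20 mol %), cumene hydroperoxide, CH2Cl2, 0 °C → rt
Reagents that add atoms: cumene hydroperoxide, CC(C)(OO)c1ccccc1
Why: Cinchona-alkaloid-mediated α-hydroxylation of a cyclic aryl β-keto ester: the tertiary amine forms a chiral ion pair with the enolate, which attacks the peroxide oxygen on one face. The minor C13 epimer is a diastereomer and is removed by chromatography; the spatial arrangement is that of the target (R only because CO2Me outranks the ketone).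

Step 17
Reactants: 25 the hydroxy keto ester of step 16
Product: 26 bis(triethylsilyl) ether of 25 (C6–OSiEt3 and C13–OSiEt3)
Conditions: Et3SiOTf, 2,6-lutidine, CH2Cl2, −78 → 0 °C
Reagents that add atoms: triethylsilyl trifluoromethanesulfonate, CC[Si](CC)(CC)OS(=O)(=O)C(F)(F)F
Why: Silyl triflate silylation of the secondary and the tertiary alcohol; the ketone has no α-hydrogen and cannot form an enol ether.

Step 18
Reactants: 26 the bis-silyl ether of step 17
Product: 27 diol: C12–OH (epimers) and C13–CH2OH; both silyl ethers retained
Conditions: i-Bu2AlH (excess), CH2Cl2, −78 → 0 °C; aq. potassium sodium tartrate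
Reagents that add atoms: none
Why: Exhaustive hydride reduction of ketone and ester; aluminium alkoxides do not promote silyl migration, and the C12 configuration is immaterial.

Step 19
Reactants: 27 the diol of step 18
Product: 28 keto aldehyde: C12 ketone and C13–CHO
Conditions: Dess–Martin periodinane, NaHCO3, CH2Cl2, 0 °C → rt
Reagents that add atoms: none
Why: Oxidation of the primary and the secondary alcohol in one operation; C13 is quaternary, so the β-keto aldehyde cannot enolise or epimerise.

Step 20
Reactants: 28 the keto aldehyde of step 19
Product: 29 bis(triethylsilyl) ether of the target (C13 vinyl)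
Conditions: Ph3PCH3Br, KN(SiMe3)2, THF, 0 °C; then 28, −78 → 0 °C
Reagents that add atoms: methyltriphenylphosphonium bromide, C[P+](c1ccccc1)(c1ccccc1)c1ccccc1.[Br-]
Why: Wittig methylenation; the aldehyde should react far faster than the hindered aryl ketone flanked by a quaternary carbon, and the remaining picolyl hydrogens are too weakly acidic for the ylide.

Step 21
Reactants: 29 the bis-silyl ether of step 20
Product: 30 Trichopsistide A
Conditions: HF·pyridine, pyridine, THF, 0 °C → rt
Reagents that add atoms: none
Why: Fluoride-mediated cleavage of both triethylsilyl ethers under buffered conditions that leave the ketal and the tertiary α-hydroxy ketone untouched.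

## Compound list

1 | 1,4-dioxaspiro[4.5]dec-6-en-8-one | O=C1C=CC2(OCCO2)CC1 | starting material
2 | rac-6,7-epoxy-1,4-dioxaspiro[4.5]decan-8-one | O=C1CCC2(OCCO2)C2OC12 | intermediate
3 | 1,4-dioxaspiro[4.5]decane-6,8-dione | O=C1CC(=O)C2(OCCO2)CC1 | intermediate
4 | 8-amino-1,4-dioxaspiro[4.5]dec-7-en-6-one | NC1=CC(=O)C2(OCCO2)CC1 | intermediate
5 | cyanoacetic acid | N#CCC(=O)O | starting material
6 | methyl 4-chloro-4-oxobutanoate | COC(=O)CCC(=O)Cl | starting material
7 | 2-cyano-6-methoxy-3,6-dioxohexanoic acid (lithium salt in the flask) | COC(=O)CCC(=O)C(C#N)C(=O)O | intermediate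
8 | methyl 5-cyano-4-oxopentanoate | COC(=O)CCC(=O)CC#N | intermediate
9 | furan-2-carbaldehyde | O=Cc1ccco1 | starting material
10 | 4′-furyl-1′,4′-dihydropyridine (racemic at C4′) | COC(=O)CCC1=C(C#N)C(c2ccco2)C2=C(CCC3(OCCO3)C2=O)N1 | intermediate
11 | 4′-furylpyridine with C5 ketone and C6 spiro-dioxolane | COC(=O)CCc1nc2CCC3(OCCO3)C(=O)c2c(-c2ccco2)c1C#N | intermediate
12 | pyridine-4′-carboxylic acid | COC(=O)CCc1nc2CCC3(OCCO3)C(=O)c2c(C(=O)O)c1C#N | intermediate
13 | mixed isobutyl carbonic anhydride of 12 | COC(=O)CCc1nc2CCC3(OCCO3)C(=O)c2c(C(=O)OC(=O)OCC(C)C)c1C#N | intermediate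
14 | 4′-diazoacetyl pyridine (key-step precursor) | COC(=O)CCc1nc2CCC3(OCCO3)C(=O)c2c(C(=O)C=[N+]=[N-])c1C#N | intermediate
15 | heptanal | CCCCCCC=O | starting material
16 | cyclic carbonyl ylide (C9 olate, C10 carbanion terminus, Oa=C5 oxocarbenium) | N#Cc1c(CCC(=O)OC)nc2c3c1C([O-])=C[O+]=C3C1(OCCO1)CC2 | intermediate
17 | (5S,10R,11S) cycloadduct with C9 ketone and C6 dioxolane | N#Cc1c(CCC(=O)OC)nc2c3c1C(=O)[C@@H]1O[C@]3(O[C@H]1CCCCCC)C1(OCCO1)CC2 | intermediate
18 | enamino ester (C12–NH2, C13–CO2Me), C9 ketone | COC(=O)C1=C(N)c2c(C1)nc3c4c2C(=O)[C@@H]5O[C@]4(O[C@H]5CCCCCC)C6(OCCO6)CC3 | intermediate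
19 | C9 alcohol of 18 (C9 epimers) | COC(=O)C1=C(N)c2c(C1)nc3c4c2C(O)[C@@H]5O[C@]4(O[C@H]5CCCCCC)C6(OCCO6)CC3 | intermediate
20 | C9 O-phenyl thionocarbonate | COC(=O)C1=C(N)c2c(C1)nc3c4c2C(OC(=S)Oc2ccccc2)[C@@H]5O[C@]4(O[C@H]5CCCCCC)C6(OCCO6)CC3 | intermediate
21 | C9-deoxygenated enamino ester | COC(=O)C1=C(N)c2c(C1)nc3c4c2C[C@@H]5O[C@]4(O[C@H]5CCCCCC)C6(OCCO6)CC3 | intermediate
22 | diketo ester (C6 ketone, C12 ketone, C13–CO2Me) | COC(=O)C1Cc2nc3c4c(c2C1=O)C[C@@H]5O[C@]4(O[C@H]5CCCCCC)C(=O)CC3 | intermediate
23 | sodium enolate of 22 | [Na+].COC(=O)C1=C([O-])c2c(C1)nc3c4c2C[C@@H]5O[C@]4(O[C@H]5CCCCCC)C(=O)CC3 | intermediate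
24 | (6S)-alcohol, β-keto ester | COC(=O)C1Cc2nc3c4c(c2C1=O)C[C@@H]5O[C@]4(O[C@H]5CCCCCC)[C@@H](O)CC3 | intermediate
25 | (13R)-α-hydroxy β-keto ester | COC(=O)[C@@]1(O)Cc2nc3c4c(c2C1=O)C[C@@H]5O[C@]4(O[C@H]5CCCCCC)[C@@H](O)CC3 | intermediate
26 | bis(triethylsilyl) ether of 25 | COC(=O)[C@@]1(O[Si](CC)(CC)CC)Cc2nc3c4c(c2C1=O)C[C@@H]5O[C@]4(O[C@H]5CCCCCC)[C@@H](O[Si](CC)(CC)CC)CC3 | intermediate
27 | diol (C12–OH epimers, C13–CH2OH) | OC[C@@]1(O[Si](CC)(CC)CC)Cc2nc3c4c(c2C1O)C[C@@H]5O[C@]4(O[C@H]5CCCCCC)[C@@H](O[Si](CC)(CC)CC)CC3 | intermediate
28 | keto aldehyde (C12 ketone, C13–CHO) | O=C[C@@]1(O[Si](CC)(CC)CC)Cc2nc3c4c(c2C1=O)C[C@@H]5O[C@]4(O[C@H]5CCCCCC)[C@@H](O[Si](CC)(CC)CC)CC3 | intermediate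
29 | bis(triethylsilyl) ether of Trichopsistide A | C=C[C@@]1(O[Si](CC)(CC)CC)Cc2nc3c4c(c2C1=O)C[C@@H]5O[C@]4(O[C@H]5CCCCCC)[C@@H](O[Si](CC)(CC)CC)CC3 | intermediate
30 | Trichopsistide A (5S,6S,10S,11S,13S in the labels used here) | C=C[C@@]1(O)Cc2nc3c4c(c2C1=O)C[C@@H]1O[C@]4(O[C@H]1CCCCCC)[C@@H](O)CC3 | target

## Step count and least certain steps

Total: 21 steps. Longest linear sequence: 20 steps (1 → 30 through steps 1–3 and 5–21); step 4 supplies 8 in one step from 5 and 6.

**Step 9 (key step).** The most likely failure is incomplete control of the ylide face. The dipolarophile is an unbranched aliphatic aldehyde, and the ylide terminus C5 is flanked by a quaternary ketal carbon; this slows the addition and may let ylide that has left the chiral catalyst react. Erosion of the exo preference and ylide dimerisation are lesser concerns. A partial safeguard is built in: once C13 is set in step 16, material of the wrong bicycle configuration is largely a diastereomer and is removed there.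
Fallback: starting from 14, the same cycloaddition is run with achiral Rh2(OAc)4 and heptanal, which should give the racemic exo cycloadduct F1. Its enantiomers are separated by preparative chromatography on a chiral stationary phase, and the route is rejoined at 17. Absolute configuration then comes from resolution instead of catalysis.

**Step 14.** The most likely failure is sluggish cleavage of the dioxolane. Its ionisation is retarded by the adjacent ketal carbon, so the acid and temperature needed may also hydrolyse the methyl ester (followed by decarboxylation), or open the bicyclic ketal once C6 is a ketone, which would allow aromatisation of the carbocycle.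
Fallback: starting from 21, dilute acid (0.5 M HCl, THF, 0 °C) hydrolyses only the enamine and should give the keto ester with the dioxolane retained F2. The dioxolane is then removed without water by exchange with acetone under In(OTf)3 catalysis, and the route is rejoined at 22.

**Step 16.** The most likely failure is poor facial selectivity. A methyl ester offers the alkaloid ion pair little steric differentiation, and the existing stereocentres are too far away to help, so much material would be lost as the C13 epimer.
Fallback: starting from 24, transesterification with tert-butanol (4-(dimethylamino)pyridine, toluene, reflux, methanol removed on 5 Å sieves) gives the tert-butyl β-keto ester F3. This is hydroxylated under phase-transfer conditions (N-(9-anthracenylmethyl)cinchonidinium chloride, cumene hydroperoxide, toluene/aqueous K2HPO4), where bulky esters are the better substrates, to give F4. Silylation as in step 17 gives F5, and LiAlH4 reduces ketone and tert-butyl ester to rejoin the route at 27.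

**Step 20.** The most likely failure is attack of the ylide on the wrong carbonyl of the non-enolisable β-keto aldehyde, or acyl cleavage of this 1,3-dicarbonyl unit after addition.
Fallback: starting from 27, the primary alcohol alone is oxidised (2,2,6,6-tetramethylpiperidin-1-oxyl, PhI(OAc)2) to the hydroxy aldehyde F6. Methylenation with the same ylide at low temperature gives the hydroxy alkene F7, in which C12 is still a carbinol, and Dess–Martin oxidation of that alcohol rejoins the route at 29.

## Further compounds

F1 | step 9 | racemic cycloadduct (1:1 mixture of 17 and its enantiomer) | N#Cc1c(CCC(=O)OC)nc2c3c1C(=O)[C@@H]1O[C@]3(O[C@H]1CCCCCC)C1(OCCO1)CC2.N#Cc1c(CCC(=O)OC)nc2c3c1C(=O)[C@H]1O[C@@]3(O[C@@H]1CCCCCC)C1(OCCO1)CC2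
F2 | step 14 | β-keto ester with the C6 dioxolane retained (C13 epimers) | COC(=O)C1Cc2nc3c4c(c2C1=O)C[C@@H]5O[C@]4(O[C@H]5CCCCCC)C6(OCCO6)CC3
F3 | step 16 | tert-butyl ester analogue of 24 | CC(C)(C)OC(=O)C1Cc2nc3c4c(c2C1=O)C[C@@H]5O[C@]4(O[C@H]5CCCCCC)[C@@H](O)CC3
F4 | step 16 | tert-butyl ester analogue of 25 (13R) | CC(C)(C)OC(=O)[C@@]1(O)Cc2nc3c4c(c2C1=O)C[C@@H]5O[C@]4(O[C@H]5CCCCCC)[C@@H](O)CC3
F5 | step 16 | bis(triethylsilyl) ether of F4 | CC(C)(C)OC(=O)[C@@]1(O[Si](CC)(CC)CC)Cc2nc3c4c(c2C1=O)C[C@@H]5O[C@]4(O[C@H]5CCCCCC)[C@@H](O[Si](CC)(CC)CC)CC3
F6 | step 20 | C12-hydroxy aldehyde (C12 epimers; both silyl ethers) | O=C[C@@]1(O[Si](CC)(CC)CC)Cc2nc3c4c(c2C1O)C[C@@H]5O[C@]4(O[C@H]5CCCCCC)[C@@H](O[Si](CC)(CC)CC)CC3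
F7 | step 20 | C12-hydroxy C13-vinyl compound (C12 epimers; both silyl ethers) | C=C[C@@]1(O[Si](CC)(CC)CC)Cc2nc3c4c(c2C1O)C[C@@H]5O[C@]4(O[C@H]5CCCCCC)[C@@H](O[Si](CC)(CC)CC)CC3
A1 | alternative 1 | pyridine-fused δ-lactone with (S)-1-(4-methoxybenzyloxy)heptyl group and dioxolane-protected cyclopentanone | O=C1O[C@@H](Cc2c1cnc1CCC3(OCCO3)c21)[C@@H](OCc1ccc(OC)cc1)CCCCCC
A2 | alternative 1 | (S)-2-(4-methoxybenzyloxy)octanal | O=C[C@@H](OCc1ccc(OC)cc1)CCCCCC
A3 | alternative 1 | methyl 4′-methyl-6′,7′-dihydrospiro[1,3-dioxolane-2,5′-cyclopenta[b]pyridine]-3′-carboxylate | COC(=O)c1cnc2CCC3(OCCO3)c2c1C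
A4 | alternative 2 | protected target with a dimethyl acetal in place of vinyl and a tert-butyldimethylsilyl ether at C6 | COC(OC)[C@@]1(O)Cc2nc3c4c(c2C1=O)C[C@@H]1O[C@]4(O[C@H]1CCCCCC)[C@@H](O[Si](C)(C)C(C)(C)C)CC3
A5 | alternative 2 | C3 aldehyde with a 3,3-dimethoxy-2-oxopropyl chain on C2 (bridged ketal and silyl ether in place) | COC(OC)C(=O)Cc1nc2c3c(c1C=O)C[C@@H]4O[C@]3(O[C@H]4CCCCCC)[C@@H](O[Si](C)(C)C(C)(C)C)CC2
A6 | alternative 2 | cis-2-(pentafluorophenyl)-5a,10b-dihydro-4H,6H-indeno[2,1-b][1,2,4]triazolo[4,3-d][1,4]oxazin-2-ium tetrafluoroborate (one enantiomer; hand not drawn) | Fc1c(F)c(F)c(F)c(F)c1-[n+]1cn2C3c4ccccc4CC3OCc2n1.F[B-](F)(F)F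
A7 | alternative 3 | bridged-ketal cyclopenta-pyridinone with free pyridine C–H next to nitrogen and a 3-chloro-1-silyloxypropyl arm | O=C1CCc2ncc3c(c21)C[C@@H]1O[C@]3(O[C@H]1CCCCCC)[C@@H](O[Si](C)(C)C(C)(C)C)CCCl
A8 | alternative 3 | cyano-diyne tethered through a 2-ethynyl-2,4,5-trisubstituted 1,3-dioxolane | N#CCCC(=O)C#CC[C@@H]1O[C@](C#C)(O[C@H]1CCCCCC)[C@@H](O[Si](C)(C)C(C)(C)C)CCCl
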